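solid substrate 0.12 M; time 6.0 min

    starting material → ring (k1 = 0.0018 /s)
    starting material + starting material ⇌ open dimer (K2 = 1.6 /M, k2 = 0.022 /M/s)
    solid substrate ⇌ starting material, rate k3*(cs3 - [starting material]) while solid is left; crystals form when [starting material] > cs3 (cs3 = 0.11 M, k3 = 0.0029 /s)
    starting material ⇌ dormant form (K4 = 1.8, k4 = 1.9 × 10⁻⁴ /s)

- Thursday's: doubling the solubility in step 3, all else as stated
- Tuesday's: doubling the dissolution coefficient of step 3, all else as stated

- the ring standing at 6.0 min, as a percentage of the solid substrate charged
- the change that raises the amount of ring at 6.0 min, in percent of the solid substrate charged most ("none" if none brings more than 2 percentage points) (Thursday's / Tuesday's / none)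
- amount of ring at 6.0 min, in percent of the solid substrate charged, after Tuesday's

- percent here means solid substrate units held: one open dimer counts as two
- two of one species on the left: rate k times its square, two consumed each time
- solid substrate is a solid; its amount is given per volume of the solution
- at the start none of the solid substrate is in solution
- run time (flask): 6.0 min

1. It is tempting to hold c(starting material) at the solubility, 0.11 M, from the first second, which gives 59.4% ring, but the solution starts empty, so we write its balance instead.

2. While solid stands, we set aside the open dimer and the dormant form: c gains the dissolution coefficient times the gap to solubility and loses the ring constant times c. The two sum to 0.00470 /s, and c climbs at that rate towards the feed level, the steady-state c at which dissolution delivers what ring closure takes, 0.0679 M.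

3. So c reaches 0.0554 M at 6.0 min, and integrating it gives ring 19.0%, with 34.9% of the charge still solid.

4. The weak link is the open dimer, which we set aside: at its equilibrium with the c of step 3, it would hold 8.18% of the charge, so we commit to 19.0% as a high figure for the ring.

5. Tuesday's moves the feed level to 0.0839 M, approached at 0.00760 /s, and the same reckoning gives ring 29.8%, again a high figure with the open dimer set aside.

6. At equal c, Thursday's dissolves faster than Tuesday's, so we choose Thursday's.

The forecast says 17.7%, Thursday's and 27.7%, with “the dimer near equilibrium and acting as a buffer”.

The flask gives 17.7%, and 27.6% after Tuesday's; Thursday's gains 13 percentage points against 9.9 points.

In the flask at 6.00 min, starting material stands at 42.1%, lower than the feed level of 56.6% of the charge, and it is still made 1.43 times faster than it is used up, each step taken net, down from 2.54 at 2.54 min. The same feed level, integrated to 2.5 min for the flask left until then, gives ring 4.31%, and that flask holds 4.17%.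

The constants belong to no real substance; the flask was simulated.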